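**Retrosynthetic overview**

1. No ring is built. Ring B is bought as diol 1 (one CH2OH oxidised to give salicylaldehyde 2). Ring A is bought as the herbicide dicamba 3, which already carries CO2H, OMe and both leaving groups in the right positions.
2. Key disconnection (C–O): the diaryl ether bond of 4, made by carboxylate-directed Ullmann coupling of the phenol oxygen of 2 with C6–Cl of 3.
3. The ring B hydroxyl is a masked formyl group: Baeyer–Villiger (Dakin-type) oxidation of 4 via formate 5 gives phenol 6.
4. Side chain and stereocentre (C–C, then benzylic C–O): C3–Cl of 6 and alkene 7 are joined and oxygenated, through 8 and 9, in one enantioselective 1,1-arylhydroxylation that gives target 10.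

Assumption: the [C@H] centre of the given SMILES is read as (R) (O > aryl > CH2 > H); that enantiomer is made.

**Route**

Step 1
Reactants: 1 2,6-bis(hydroxymethyl)-4-methylphenol
Product: 2 2-hydroxy-3-(hydroxymethyl)-5-methylbenzaldehyde
Conditions: MnO2 (activated, 6 equiv), CHCl3, rt
Reagents that add atoms: none
Why: Chemoselective benzylic alcohol oxidation on MnO2, which can be stopped after the first CH2OH because the new formyl group hydrogen-bonds the phenol and makes the ring electron-poorer; no stereocentre is involved.

Step 2
Reactants: 3 dicamba (3,6-dichloro-2-methoxybenzoic acid); 2 2-hydroxy-3-(hydroxymethyl)-5-methylbenzaldehyde (1.2 equiv)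
Product: 4 3-chloro-6-[2-formyl-6-(hydroxymethyl)-4-methylphenoxy]-2-methoxybenzoic acid
Conditions: CuI (10 mol %), Cu powder (10 mol %), K2CO3 (3 equiv), pyridine (0.3 equiv), DMF, 110 °C, N2
Reagents that add atoms: none
Why: Ullmann–Goldberg diaryl ether condensation with the ortho-carboxylate effect: the potassium carboxylate of 3 holds copper next to C6–Cl, so only this chloride (not C3–Cl beside OMe) is replaced by the phenoxide of 2, the only oxygen of 2 that carbonate deprotonates; no stereocentre is involved.

Step 3
Reactants: 4 3-chloro-6-[2-formyl-6-(hydroxymethyl)-4-methylphenoxy]-2-methoxybenzoic acid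
Product: 6 3-chloro-6-[2-hydroxy-6-(hydroxymethyl)-4-methylphenoxy]-2-methoxybenzoic acid, via aryl formate 5 (not isolated)
Conditions: mCPBA (1.2 equiv), CH2Cl2, 0 °C to rt; then Et3N (3 equiv), MeOH, rt
Reagents that add atoms: mCPBA (3-chloroperoxybenzoic acid), SMILES OOC(=O)c1cccc(Cl)c1
Why: Baeyer–Villiger oxidation of an ortho-aryloxy benzaldehyde (Dakin-type), in which the oxygen-substituted aryl group migrates in preference to hydrogen to give formate 5, cleaved by base-catalysed methanolysis; peracid leaves the aryl chloride, the acid and the benzylic alcohol alone, and no stereocentre is involved.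

Step 4
Reactants: 6 3-chloro-6-[2-hydroxy-6-(hydroxymethyl)-4-methylphenoxy]-2-methoxybenzoic acid; 7 2-methylbut-3-en-2-ol (3 equiv)
Product: 10 3-[(1R)-1,3-dihydroxy-3-methylbutyl]-6-[2-hydroxy-6-(hydroxymethyl)-4-methylphenoxy]-2-methoxybenzoic acid, via styrenyl alcohol 8 (not isolated), via benzylic hydrogencarbonate 9 (not isolated)
Conditions: Pd2(dba)3 (2.5 mol %), the Josiphos ligand 1-[2-(dicyclohexylphosphino)ferrocenyl]ethyldi-tert-butylphosphine (6 mol %, enantiomer chosen for the configuration of 10), KHCO3 (5 equiv), t-AmOH/H2O 3:1, 90 °C, N2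
Reagents that add atoms: potassium hydrogencarbonate (KHCO3), SMILES [K+].OC(=O)[O-]
Why: Proposed new method: a redox-neutral, enantioselective palladium-catalysed 1,1-arylhydroxylation of a terminal alkene by an aryl chloride; zerovalent palladium on the electron-rich ferrocenyl diphosphine inserts into C3–Cl, the cationic aryl–palladium formed in the aqueous alcohol adds to the CH2 terminus of 7 (Heck insertion), β-hydride elimination can only go toward the benzylic CH2 because the carbinol carbon is quaternary, and the palladium hydride stays on or returns to styrene 8 (no strong base strips it, and no acid is present that would ionise the tertiary allylic alcohol) and re-inserts the other way round to an η3-benzyl palladium cation; hydrogencarbonate then attacks the benzylic carbon anti to palladium inside the chiral pocket, the two diastereomeric benzyl complexes interconverting by β-H elimination/re-insertion, so the ligand sets the only stereocentre in this C–O bond-forming event (which ligand antipode gives (R) cannot be predicted and is fixed in the first run; both are sold), and monoester 9 loses CO2 to give the alcohol and zerovalent palladium; closest known reaction types are the palladium-catalysed 1,1-arylacetoxylation, 1,1-arylborylation and 1,1-fluoroarylation of terminal alkenes (same Heck/chain-walk/π-benzyl sequence, but oxidative and with aryl-tin or aryl-boron partners), the enantioselective palladium-catalysed hydroamination of vinylarenes through η3-benzyl intermediates, and asymmetric allylic substitution with hydrogencarbonate as hydroxide equivalent.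

**Compound list**

1 | 2,6-bis(hydroxymethyl)-4-methylphenol | Cc1cc(CO)c(O)c(CO)c1 | starting material
2 | 2-hydroxy-3-(hydroxymethyl)-5-methylbenzaldehyde | Cc1cc(CO)c(O)c(C=O)c1 | intermediate
3 | dicamba (3,6-dichloro-2-methoxybenzoic acid) | COc1c(Cl)ccc(Cl)c1C(=O)O | starting material
4 | 3-chloro-6-[2-formyl-6-(hydroxymethyl)-4-methylphenoxy]-2-methoxybenzoic acid | COc1c(Cl)ccc(Oc2c(C=O)cc(C)cc2CO)c1C(=O)O | intermediate
5 | 3-chloro-6-[2-(formyloxy)-6-(hydroxymethyl)-4-methylphenoxy]-2-methoxybenzoic acid (aryl formate, not isolated) | COc1c(Cl)ccc(Oc2c(OC=O)cc(C)cc2CO)c1C(=O)O | intermediate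
6 | 3-chloro-6-[2-hydroxy-6-(hydroxymethyl)-4-methylphenoxy]-2-methoxybenzoic acid | COc1c(Cl)ccc(Oc2c(O)cc(C)cc2CO)c1C(=O)O | intermediate
7 | 2-methylbut-3-en-2-ol | C=CC(C)(C)O | starting material
8 | 3-[(E)-3-hydroxy-3-methylbut-1-en-1-yl]-6-[2-hydroxy-6-(hydroxymethyl)-4-methylphenoxy]-2-methoxybenzoic acid (styrenyl alcohol, not isolated) | COc1c(/C=C/C(C)(C)O)ccc(Oc2c(O)cc(C)cc2CO)c1C(=O)O | intermediate
9 | 3-[(1R)-1-(carboxyoxy)-3-hydroxy-3-methylbutyl]-6-[2-hydroxy-6-(hydroxymethyl)-4-methylphenoxy]-2-methoxybenzoic acid (benzylic hydrogencarbonate, not isolated) | COc1c([C@H](OC(=O)O)CC(C)(C)O)ccc(Oc2c(O)cc(C)cc2CO)c1C(=O)O | intermediate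
10 | 3-[(1R)-1,3-dihydroxy-3-methylbutyl]-6-[2-hydroxy-6-(hydroxymethyl)-4-methylphenoxy]-2-methoxybenzoic acid (CNP0452050.1) | COc1c([C@H](O)CC(C)(C)O)ccc(Oc2c(O)cc(C)cc2CO)c1C(=O)O | target

**Step count and risks**

Total steps: 4. Longest linear sequence: 4 (1 → 2 → 4 → 6 → 10). No protecting groups are used.

The step most likely to fail is step 4, because it is new. The likely failure modes are:
- slow oxidative addition at the electron-rich C3–Cl;
- release of 8 as a plain Heck product that does not re-enter;
- attack of the substrate's own phenoxide or carboxylate on the benzyl complex;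
- palladium ionisation of the tertiary allylic alcohol;
- low enantioselectivity.

Its fallback uses known chemistry only, sets out from 6 and comes back at 10. A conventional Heck reaction of 6 with 7 (Pd2(dba)3, [HP(t-Bu)3]BF4, Cs2CO3, DMA, 110 °C) is run to isolate styrenyl alcohol 8. Compound 8 is persilylated in the flask with N,O-bis(trimethylsilyl)acetamide (cat. TMSCl, THF, 50 °C) to the tetrakis(trimethylsilyl) derivative F1, so that no acidic proton meets the hydride. F1 undergoes copper-hydride-catalysed enantioselective Markovnikov hydroboration (Cu(OAc)2, (S)-DTBM-SEGPHOS, pinacolborane, THF, rt) to the (R)-benzylic pinacolboronate F2. The (S)-ligand is the expected choice by analogy with styrene hydrocupration and should be confirmed on a model. NaBO3·4H2O in THF/H2O, then dilute HCl in MeOH, oxidises the C–B bond with retention and removes the silyl groups, giving 10.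

Second in risk is step 2. The phenoxide of 2 is hindered, electron-poor and chelating; the o-hydroxybenzyl alcohol can self-condense through a quinone methide near 110 °C; and forcing the aryl chloride invites protodecarboxylation. The fallback sets out from 3 and 1 and comes back at 4, and moves the aldehyde formation behind the ether formation. Dicamba 3 is coupled under the same copper/carbonate conditions, at 90–100 °C, with the formyl-free and more nucleophilic diol 1 to give 3-chloro-6-[2,6-bis(hydroxymethyl)-4-methylphenoxy]-2-methoxybenzoic acid F3. One of its two equivalent benzylic alcohols is then oxidised (MnO2, CHCl3, stopped near half conversion) to reach 4. This oxidation is statistical, under 50 % per pass, with diol and over-oxidised dialdehyde recycled by NaBH4.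

Third is step 3. The aryloxy group is only a modest donor, so hydrogen migration (giving a ring B carboxylic acid) and over-oxidation can compete. The fallback sets out from 2 and comes back at 6, and places the Dakin oxidation before the coupling, where it is textbook on a free salicylaldehyde. Compound 2 with H2O2/NaOH (H2O, 0 °C to rt) gives 3-(hydroxymethyl)-5-methylbenzene-1,2-diol F4. Mono-allylation at the less hindered phenol remote from CH2OH (allyl bromide 1.0 equiv, K2CO3, acetone, rt) gives 2-(allyloxy)-6-(hydroxymethyl)-4-methylphenol F5; the regioselectivity of this step is expected on steric grounds, not assured. Ullmann coupling of F5 with 3 as in step 2 gives 6-[2-(allyloxy)-6-(hydroxymethyl)-4-methylphenoxy]-3-chloro-2-methoxybenzoic acid F6. Pd(PPh3)4 with morpholine (THF, rt) removes the allyl group without touching the aryl chloride and returns 6.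

**Further compounds**

F1 | step 4 | trimethylsilyl 2-methoxy-3-[(E)-3-methyl-3-(trimethylsilyloxy)but-1-en-1-yl]-6-[4-methyl-2-(trimethylsilyloxy)-6-(trimethylsilyloxymethyl)phenoxy]benzoate | COc1c(/C=C/C(C)(C)O[Si](C)(C)C)ccc(Oc2c(O[Si](C)(C)C)cc(C)cc2CO[Si](C)(C)C)c1C(=O)O[Si](C)(C)C
F2 | step 4 | trimethylsilyl 2-methoxy-3-[(1R)-3-methyl-1-(4,4,5,5-tetramethyl-1,3,2-dioxaborolan-2-yl)-3-(trimethylsilyloxy)butyl]-6-[4-methyl-2-(trimethylsilyloxy)-6-(trimethylsilyloxymethyl)phenoxy]benzoate | COc1c([C@H](B2OC(C)(C)C(C)(C)O2)CC(C)(C)O[Si](C)(C)C)ccc(Oc3c(O[Si](C)(C)C)cc(C)cc3CO[Si](C)(C)C)c1C(=O)O[Si](C)(C)C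
F3 | step 2 | 3-chloro-6-[2,6-bis(hydroxymethyl)-4-methylphenoxy]-2-methoxybenzoic acid | COc1c(Cl)ccc(Oc2c(CO)cc(C)cc2CO)c1C(=O)O
F4 | step 3 | 3-(hydroxymethyl)-5-methylbenzene-1,2-diol | Cc1cc(O)c(O)c(CO)c1
F5 | step 3 | 2-(allyloxy)-6-(hydroxymethyl)-4-methylphenol | C=CCOc1cc(C)cc(CO)c1O
F6 | step 3 | 6-[2-(allyloxy)-6-(hydroxymethyl)-4-methylphenoxy]-3-chloro-2-methoxybenzoic acid | COc1c(Cl)ccc(Oc2c(OCC=C)cc(C)cc2CO)c1C(=O)O
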